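**Retrosynthetic overview**

1. The ten-membered ring is closed last by ring-closing metathesis of two vinyl epoxides (C2=C3, Z).
2. The butenolide comes from a Nozaki–Hiyama–Kishi addition of (Z)-β-iodoenoate 25 to epoxy aldehyde 4 (C6–C7), followed by lactonisation.
3. Both oxiranes come from Katsuki–Sharpless epoxidation of allylic alcohols 2 and 24, each with L-(+)-tartrate.
4. The C7–C8–C9–C10 chain comes from the key skeletal step: a Wolff 1,2-alkenyl shift of dienyl diazoketone 13 with alkynyllithium capture of the ketene (inserts C9, keeps the C10=C1 geometry), then Noyori reduction (C8).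
5. Ring order: the two oxiranes (on separate fragments), then the butenolide, then the ten-membered carbocycle.

Assumption: stereodescriptors are taken as drawn (8S,10S,1R,4R,5S,6S in germacranolide labels C1–C15, with C14 = CH2OH carbon, C15 = methyl, C11–C13 = lactone side; (R)-2-methylbutanoate); formaldehyde and Me3SiCHN2 are treated as reagents.

**Route**

Step 1
Reactants: 1 (Z)-3-methylpent-2-en-4-yn-1-ol
Product: 2 (Z)-3-methylpenta-2,4-dien-1-ol
Conditions: H2 (1 atm), Pd/CaCO3 poisoned with Pb(OAc)2, quinoline, EtOAc, 0 °C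
Reagents that add atoms: none
Why: Lindlar semihydrogenation stops a terminal alkyne at the alkene and leaves the trisubstituted Z-alkene of 1 untouched.

Step 2
Reactants: 2 (Z)-3-methylpenta-2,4-dien-1-ol
Product: 3 [(2S,3R)-3-ethenyl-3-methyloxiran-2-yl]methanol
Conditions: Ti(OiPr)4 (10 mol%), L-(+)-diisopropyl tartrate (12 mol%), t-BuOOH, 4 Å MS, CH2Cl2, −20 °C
Reagents that add atoms: tert-butyl hydroperoxide (CC(C)(C)OO)
Why: Katsuki–Sharpless asymmetric epoxidation attacks only the allylic-alcohol alkene, and L-(+)-tartrate gives the (2S,3R)-epoxide (same sense as nerol), setting C4 and C5 with the cis arrangement inherited from the Z-alkene.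

Step 3
Reactants: 3 [(2S,3R)-3-ethenyl-3-methyloxiran-2-yl]methanol
Product: 4 (2R,3R)-3-ethenyl-3-methyloxirane-2-carbaldehyde
Conditions: TEMPO (10 mol%), PhI(OAc)2, CH2Cl2, rt; used crude
Reagents that add atoms: none
Why: TEMPO/PhI(OAc)2 oxidation stops at the aldehyde under near-neutral conditions that neither open the epoxide nor epimerise the α-centre (the descriptor changes only by priority).

Step 4
Reactants: 5 acrolein; 6 methyl acrylate
Product: 7 methyl 3-hydroxy-2-methylidenepent-4-enoate (racemic)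
Conditions: DABCO (20 mol%), excess 6, slow addition of 5, rt
Reagents that add atoms: none
Why: Morita–Baylis–Hillman reaction: the DABCO-derived ammonium enolate of the acrylate adds to the aldehyde carbon of acrolein.

Step 5
Reactants: 7 methyl 3-hydroxy-2-methylidenepent-4-enoate
Product: 9 methyl (2E)-2-(hydroxymethyl)penta-2,4-dienoate, via acetate 8 (not isolated)
Conditions: Ac2O, pyridine, DMAP (cat.), CH2Cl2, 0 °C; then DABCO (cat.), NaHCO3, THF–H2O, rt
Reagents that add atoms: water (O)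
Why: SN2′–SN2′ allylic transposition of a Morita–Baylis–Hillman acetate gives the conjugated primary alcohol as the thermodynamic (E)-isomer, with the ester trans and the CH2OH cis to the vinyl group (the later C14/C2 relationship).

Step 6
Reactants: 9 methyl (2E)-2-(hydroxymethyl)penta-2,4-dienoate
Product: 10 methyl (2E)-2-({[tert-butyl(dimethyl)silyl]oxy}methyl)penta-2,4-dienoate
Conditions: TBSCl, imidazole, DMF, 0 °C to rt
Reagents that add atoms: tert-butyl(chloro)dimethylsilane (CC(C)(C)[Si](C)(C)Cl)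
Why: Standard silylation of a primary alcohol protects C14–OH through the organolithium and acylation steps.

Step 7
Reactants: 10 methyl (2E)-2-({[tert-butyl(dimethyl)silyl]oxy}methyl)penta-2,4-dienoate
Product: 11 (2E)-2-({[tert-butyl(dimethyl)silyl]oxy}methyl)penta-2,4-dienoic acid
Conditions: LiOH, THF–H2O, 0 °C to rt; then cold dilute HCl to pH 4
Reagents that add atoms: lithium hydroxide ([Li+].[OH-])
Why: Saponification of the methyl ester; the TBS ether and the alkene geometry survive.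

Step 8
Reactants: 11 (2E)-2-({[tert-butyl(dimethyl)silyl]oxy}methyl)penta-2,4-dienoic acid
Product: 13 (3E)-3-({[tert-butyl(dimethyl)silyl]oxy}methyl)-1-diazohexa-3,5-dien-2-one, via acid chloride 12 (not isolated)
Conditions: 1-chloro-N,N,2-trimethylprop-1-en-1-amine, CH2Cl2, 0 °C; then Me3SiCHN2, MeCN–THF, 0 °C
Reagents that add atoms: (trimethylsilyl)diazomethane (C[Si](C)(C)C=[N+]=[N-])
Why: Neutral acid-chloride formation and acylation of the diazoalkane (first stage of an Arndt–Eistert homologation) give the diazoketone without touching the TBS ether or the diene.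

Step 9
Reactants: 13 (3E)-3-({[tert-butyl(dimethyl)silyl]oxy}methyl)-1-diazohexa-3,5-dien-2-one; 14 methyl propiolate
Product: 18 methyl (6Z)-6-({[tert-butyl(dimethyl)silyl]oxy}methyl)-4-oxonona-6,8-dien-2-ynoate, via alkynyllithium 15 (not isolated), via vinylketene 16 (not isolated), via lithium enolate 17 (not isolated)
Conditions: 14, LiN(SiMe3)2, THF, −78 °C; separately 13, hν (450 nm), THF, −78 °C, then cannula transfer onto 15; AcOH, −78 °C
Reagents that add atoms: none
Why: Proposed new method: Wolff rearrangement with carbon-nucleophile capture — photolysis expels N2 and the dienyl group shifts from the carbonyl carbon to the former diazo carbon with retention of alkene geometry (the 1,2-shift that inserts C9); vinylketene 16 cannot electrocyclise because its ketene and vinyl ends are trans across C10=C1, so alkynyllithium 15 adds to the ketene carbon (C7–C8 bond) to give enolate 17, and kinetic C9-protonation gives the skipped ynone; closest known reaction types are the Arndt–Eistert homologation (ketene trapped by O- or N-nucleophiles) and the addition of organolithiums to ketenes.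

Step 10
Reactants: 18 methyl (6Z)-6-({[tert-butyl(dimethyl)silyl]oxy}methyl)-4-oxonona-6,8-dien-2-ynoate
Product: 19 methyl (4S,6Z)-6-({[tert-butyl(dimethyl)silyl]oxy}methyl)-4-hydroxynona-6,8-dien-2-ynoate
Conditions: RuCl[(S,S)-TsDPEN](p-cymene) (1 mol%), i-PrOH, rt
Reagents that add atoms: none
Why: Noyori asymmetric transfer hydrogenation of an alkynyl ketone: the (S,S)-catalyst delivers hydride to the face that gives the (S)-propargylic alcohol (C8) under base-free conditions that leave the alkyne, the diene and the acidic C9 methylene alone.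

Step 11
Reactants: 19 methyl (4S,6Z)-6-({[tert-butyl(dimethyl)silyl]oxy}methyl)-4-hydroxynona-6,8-dien-2-ynoate; 20 (2R)-2-methylbutanoic acid
Product: 21 methyl (4S,6Z)-6-({[tert-butyl(dimethyl)silyl]oxy}methyl)-4-{[(2R)-2-methylbutanoyl]oxy}nona-6,8-dien-2-ynoate
Conditions: N,N′-diisopropylcarbodiimide, DMAP (5 mol%), CH2Cl2, −20 to 0 °C
Reagents that add atoms: none
Why: Steglich esterification at the unhindered propargylic stage; carbodiimide activation at low temperature keeps the (R)-α-centre of the acid, and no strong base is used after this point.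

Step 12
Reactants: 21 methyl (4S,6Z)-6-({[tert-butyl(dimethyl)silyl]oxy}methyl)-4-{[(2R)-2-methylbutanoyl]oxy}nona-6,8-dien-2-ynoate
Product: 22 methyl (2Z,4S,6Z)-6-({[tert-butyl(dimethyl)silyl]oxy}methyl)-2-(hydroxymethyl)-3-iodo-4-{[(2R)-2-methylbutanoyl]oxy}nona-2,6,8-trienoate
Conditions: MgI2, (CH2O)n, CH2Cl2, 0 °C to rt; H2O work-up
Reagents that add atoms: magnesium iodide ([Mg+2].[I-].[I-]); formaldehyde (C=O)
Why: β-Iodo Morita–Baylis–Hillman (iodide conjugate addition–aldol) reaction: iodide adds to the ynoate β-carbon (C7) and the magnesium allenolate traps formaldehyde at C11, giving the (Z)-isomer with iodine cis to the ester.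

Step 13
Reactants: 22 methyl (2Z,4S,6Z)-6-({[tert-butyl(dimethyl)silyl]oxy}methyl)-2-(hydroxymethyl)-3-iodo-4-{[(2R)-2-methylbutanoyl]oxy}nona-2,6,8-trienoate
Product: 23 methyl (2Z,4S,6Z)-2-(acetoxymethyl)-6-({[tert-butyl(dimethyl)silyl]oxy}methyl)-3-iodo-4-{[(2R)-2-methylbutanoyl]oxy}nona-2,6,8-trienoate
Conditions: Ac2O, pyridine, CH2Cl2, 0 °C
Reagents that add atoms: acetic anhydride (CC(=O)OC(C)=O)
Why: Acetylation of the only free hydroxyl installs the C13 acetate.

Step 14
Reactants: 23 methyl (2Z,4S,6Z)-2-(acetoxymethyl)-6-({[tert-butyl(dimethyl)silyl]oxy}methyl)-3-iodo-4-{[(2R)-2-methylbutanoyl]oxy}nona-2,6,8-trienoate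
Product: 24 methyl (2Z,4S,6Z)-2-(acetoxymethyl)-6-(hydroxymethyl)-3-iodo-4-{[(2R)-2-methylbutanoyl]oxy}nona-2,6,8-trienoate
Conditions: HF·pyridine, pyridine, THF, 0 °C
Reagents that add atoms: none
Why: Buffered fluoride desilylation frees the C14 hydroxyl without touching the esters, the vinyl iodide or the diene.

Step 15
Reactants: 24 methyl (2Z,4S,6Z)-2-(acetoxymethyl)-6-(hydroxymethyl)-3-iodo-4-{[(2R)-2-methylbutanoyl]oxy}nona-2,6,8-trienoate
Product: 25 methyl (2Z,4S)-2-(acetoxymethyl)-5-[(2S,3R)-3-ethenyl-2-(hydroxymethyl)oxiran-2-yl]-3-iodo-4-{[(2R)-2-methylbutanoyl]oxy}pent-2-enoate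
Conditions: Ti(OiPr)4 (20 mol%), L-(+)-diisopropyl tartrate (24 mol%), t-BuOOH, 4 Å MS, CH2Cl2, −20 °C
Reagents that add atoms: tert-butyl hydroperoxide (CC(C)(C)OO)
Why: Katsuki–Sharpless asymmetric epoxidation is directed by the C14 hydroxyl to the C10=C1 alkene only (terminal vinyl and iodoenoate are inert), and L-(+)-tartrate gives the (2S,3R)-oxirane, setting C10 and C1 with the trans ring-carbon arrangement fixed by the alkene geometry.

Step 16
Reactants: 25 methyl (2Z,4S)-2-(acetoxymethyl)-5-[(2S,3R)-3-ethenyl-2-(hydroxymethyl)oxiran-2-yl]-3-iodo-4-{[(2R)-2-methylbutanoyl]oxy}pent-2-enoate; 4 (2R,3R)-3-ethenyl-3-methyloxirane-2-carbaldehyde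
Product: 26 (1S)-1-{(2S)-4-(acetoxymethyl)-2-[(2S,3R)-3-ethenyl-3-methyloxiran-2-yl]-5-oxo-2,5-dihydrofuran-3-yl}-2-[(2S,3R)-3-ethenyl-2-(hydroxymethyl)oxiran-2-yl]ethyl (2R)-2-methylbutanoate
Conditions: CrCl2 (4 equiv), NiCl2 (2 mol%), DMSO–THF, rt; aqueous work-up
Reagents that add atoms: none
Why: Nozaki–Hiyama–Kishi coupling: the configurationally stable alkenylchromium adds to the epoxy aldehyde in the Felkin–Anh sense (anti to the oxirane C–O bond), giving the 6S centre, and the alkoxide, cis to the methyl ester, lactonises to the butenolide.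

Step 17
Reactants: 26 (1S)-1-{(2S)-4-(acetoxymethyl)-2-[(2S,3R)-3-ethenyl-3-methyloxiran-2-yl]-5-oxo-2,5-dihydrofuran-3-yl}-2-[(2S,3R)-3-ethenyl-2-(hydroxymethyl)oxiran-2-yl]ethyl (2R)-2-methylbutanoate
Product: 27 CNP0108300.1 (target)
Conditions: RuCl2(H2IMes)(=CH-C6H4-2-OiPr) (second-generation Hoveyda–Grubbs catalyst, 15 mol%), 1,4-benzoquinone (cat.), toluene, 1 mM, 80 °C
Reagents that add atoms: none
Why: Ring-closing metathesis of the two vinyl oxiranes at high dilution; a ten-membered ring carrying two fused oxiranes and the butenolide is expected to accept only the Z-alkene, and no protecting group remains to be removed.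

**Compound list**

1 | (Z)-3-methylpent-2-en-4-yn-1-ol | C#C/C(C)=C\CO | starting material
2 | (Z)-3-methylpenta-2,4-dien-1-ol | C=C/C(C)=C\CO | intermediate
3 | [(2S,3R)-3-ethenyl-3-methyloxiran-2-yl]methanol | C=C[C@@]1(C)O[C@H]1CO | intermediate
4 | (2R,3R)-3-ethenyl-3-methyloxirane-2-carbaldehyde | C=C[C@@]1(C)O[C@H]1C=O | intermediate
5 | acrolein | C=CC=O | starting material
6 | methyl acrylate | C=CC(=O)OC | starting material
7 | methyl 3-hydroxy-2-methylidenepent-4-enoate (racemic) | C=CC(O)C(=C)C(=O)OC | intermediate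
8 | methyl 3-acetoxy-2-methylidenepent-4-enoate (racemic) | C=CC(OC(C)=O)C(=C)C(=O)OC | intermediate
9 | methyl (2E)-2-(hydroxymethyl)penta-2,4-dienoate | C=C/C=C(\CO)C(=O)OC | intermediate
10 | methyl (2E)-2-({[tert-butyl(dimethyl)silyl]oxy}methyl)penta-2,4-dienoate | C=C/C=C(\CO[Si](C)(C)C(C)(C)C)C(=O)OC | intermediate
11 | (2E)-2-({[tert-butyl(dimethyl)silyl]oxy}methyl)penta-2,4-dienoic acid | C=C/C=C(\CO[Si](C)(C)C(C)(C)C)C(=O)O | intermediate
12 | (2E)-2-({[tert-butyl(dimethyl)silyl]oxy}methyl)penta-2,4-dienoyl chloride | C=C/C=C(\CO[Si](C)(C)C(C)(C)C)C(Cl)=O | intermediate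
13 | (3E)-3-({[tert-butyl(dimethyl)silyl]oxy}methyl)-1-diazohexa-3,5-dien-2-one | C=C/C=C(\CO[Si](C)(C)C(C)(C)C)C(=O)C=[N+]=[N-] | intermediate
14 | methyl propiolate | C#CC(=O)OC | starting material
15 | lithium 3-methoxy-3-oxoprop-1-yn-1-ide | [Li+].[C-]#CC(=O)OC | intermediate
16 | (3Z)-3-({[tert-butyl(dimethyl)silyl]oxy}methyl)hexa-1,3,5-trien-1-one | C=C/C=C(\CO[Si](C)(C)C(C)(C)C)C=C=O | intermediate
17 | lithium (6Z)-6-({[tert-butyl(dimethyl)silyl]oxy}methyl)-1-methoxy-1-oxonona-4,6,8-trien-2-yn-4-olate | [Li+].COC(=O)C#CC([O-])=C/C(CO[Si](C)(C)C(C)(C)C)=C/C=C | intermediate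
18 | methyl (6Z)-6-({[tert-butyl(dimethyl)silyl]oxy}methyl)-4-oxonona-6,8-dien-2-ynoate | COC(=O)C#CC(=O)C/C(CO[Si](C)(C)C(C)(C)C)=C/C=C | intermediate
19 | methyl (4S,6Z)-6-({[tert-butyl(dimethyl)silyl]oxy}methyl)-4-hydroxynona-6,8-dien-2-ynoate | COC(=O)C#C[C@@H](O)C/C(CO[Si](C)(C)C(C)(C)C)=C/C=C | intermediate
20 | (2R)-2-methylbutanoic acid | CC[C@@H](C)C(=O)O | starting material
21 | methyl (4S,6Z)-6-({[tert-butyl(dimethyl)silyl]oxy}methyl)-4-{[(2R)-2-methylbutanoyl]oxy}nona-6,8-dien-2-ynoate | CC[C@@H](C)C(=O)O[C@H](C#CC(=O)OC)C/C(CO[Si](C)(C)C(C)(C)C)=C/C=C | intermediate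
22 | methyl (2Z,4S,6Z)-6-({[tert-butyl(dimethyl)silyl]oxy}methyl)-2-(hydroxymethyl)-3-iodo-4-{[(2R)-2-methylbutanoyl]oxy}nona-2,6,8-trienoate | COC(=O)/C(CO)=C(\I)[C@@H](OC(=O)[C@H](C)CC)C/C(CO[Si](C)(C)C(C)(C)C)=C/C=C | intermediate
23 | methyl (2Z,4S,6Z)-2-(acetoxymethyl)-6-({[tert-butyl(dimethyl)silyl]oxy}methyl)-3-iodo-4-{[(2R)-2-methylbutanoyl]oxy}nona-2,6,8-trienoate | COC(=O)/C(COC(C)=O)=C(\I)[C@@H](OC(=O)[C@H](C)CC)C/C(CO[Si](C)(C)C(C)(C)C)=C/C=C | intermediate
24 | methyl (2Z,4S,6Z)-2-(acetoxymethyl)-6-(hydroxymethyl)-3-iodo-4-{[(2R)-2-methylbutanoyl]oxy}nona-2,6,8-trienoate | COC(=O)/C(COC(C)=O)=C(\I)[C@@H](OC(=O)[C@H](C)CC)C/C(CO)=C/C=C | intermediate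
25 | methyl (2Z,4S)-2-(acetoxymethyl)-5-[(2S,3R)-3-ethenyl-2-(hydroxymethyl)oxiran-2-yl]-3-iodo-4-{[(2R)-2-methylbutanoyl]oxy}pent-2-enoate | COC(=O)/C(COC(C)=O)=C(\I)[C@@H](OC(=O)[C@H](C)CC)C[C@@]1(CO)O[C@@H]1C=C | intermediate
26 | (1S)-1-{(2S)-4-(acetoxymethyl)-2-[(2S,3R)-3-ethenyl-3-methyloxiran-2-yl]-5-oxo-2,5-dihydrofuran-3-yl}-2-[(2S,3R)-3-ethenyl-2-(hydroxymethyl)oxiran-2-yl]ethyl (2R)-2-methylbutanoate | CC[C@@H](C)C(=O)O[C@@H](C[C@@]1(CO)O[C@@H]1C=C)C1=C(COC(C)=O)C(=O)O[C@@H]1[C@@H]1O[C@]1(C)C=C | intermediate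
27 | CNP0108300.1: 13-acetoxy-14-hydroxy-8-[(2R)-2-methylbutanoyloxy]-1,10:4,5-diepoxygermacra-2Z,7(11)-dien-12,6-olide (1R,4R,5S,6S,8S,10S) | CC[C@@H](C)C(=O)O[C@H]1C[C@@]2(CO)O[C@@H]2/C=C\[C@@]2(C)O[C@H]2[C@H]2OC(=O)C(COC(C)=O)=C12 | target

**Step count and risks**

Total: 17 steps. Longest linear sequence: 14 steps (steps 4 to 17, from 5 and 6 to 27).

Most likely to fail:

- Step 9 (the new Wolff–alkynylation). Risks are ketene dimerisation and γ-protonation of enolate 17. The fallback sets out from 13 and comes back at 18: a PhCO2Ag/Et3N-promoted Wolff rearrangement of 13 in THF with MeNH(OMe) gives the Weinreb amide (3Z)-3-({[tert-butyl(dimethyl)silyl]oxy}methyl)-N-methoxy-N-methylhexa-3,5-dienamide F1. Adding F1 to alkynyllithium 15 at −78 °C, followed by buffered work-up, gives 18. This is a classical Arndt–Eistert homologation followed by a Weinreb ketone synthesis.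

- Step 16 (Nozaki–Hiyama–Kishi union). Risks are the hindered tetrasubstituted iodoenoate and modest Felkin selectivity. The fallback sets out from 4 and 25 and comes back at 26, and sets C6 by ketone reduction instead of C–C addition. Pinnick oxidation of 4 (NaClO2, NaH2PO4, 2-methylbut-2-ene) gives (2R,3R)-3-ethenyl-3-methyloxirane-2-carboxylic acid F2. PhSH/DCC converts F2 into S-phenyl (2R,3R)-3-ethenyl-3-methyloxirane-2-carbothioate F3. In parallel, 25 with (Me3Sn)2 and Pd(PPh3)4 gives methyl (2Z,4S)-2-(acetoxymethyl)-5-[(2S,3R)-3-ethenyl-2-(hydroxymethyl)oxiran-2-yl]-4-{[(2R)-2-methylbutanoyl]oxy}-3-(trimethylstannyl)pent-2-enoate F4. Liebeskind–Srogl coupling of F3 with F4 (Pd2(dba)3, P(2-furyl)3, copper thiophene-2-carboxylate with monovalent copper) gives methyl (2Z,4S)-2-(acetoxymethyl)-3-{[(2R,3R)-3-ethenyl-3-methyloxiran-2-yl]carbonyl}-5-[(2S,3R)-3-ethenyl-2-(hydroxymethyl)oxiran-2-yl]-4-{[(2R)-2-methylbutanoyl]oxy}pent-2-enoate F5. Chelation-controlled reduction of F5 with Zn(BH4)2 at −78 °C delivers hydride to give the same 6S alcohol, which lactonises to 26.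

- Step 17 (ten-membered ring-closing metathesis). Risks are dimerisation and E/Z control. The fallback sets out from 25 and 4 and comes back at 27, swapping the order of ring closure and fragment union. Z-selective cross-metathesis of 25 with excess 4, using Ru(3,6-dichlorobenzene-1,2-dithiolate)(H2IMes)(=CH-C6H4-2-OiPr), gives the open-chain methyl (2Z,4S)-2-(acetoxymethyl)-5-[(2S,3R)-3-{(Z)-2-[(2R,3R)-3-formyl-2-methyloxiran-2-yl]ethenyl}-2-(hydroxymethyl)oxiran-2-yl]-3-iodo-4-{[(2R)-2-methylbutanoyl]oxy}pent-2-enoate F6. An intramolecular Nozaki–Hiyama–Kishi reaction of F6 (CrCl2, NiCl2 cat., DMSO–THF, 2 mM) then closes the ten-membered ring and lactonises to 27.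

Further compounds
F1 | step 9 | (3Z)-3-({[tert-butyl(dimethyl)silyl]oxy}methyl)-N-methoxy-N-methylhexa-3,5-dienamide | CON(C)C(=O)C/C(CO[Si](C)(C)C(C)(C)C)=C/C=C
F2 | step 16 | (2R,3R)-3-ethenyl-3-methyloxirane-2-carboxylic acid | C=C[C@@]1(C)O[C@H]1C(=O)O
F3 | step 16 | S-phenyl (2R,3R)-3-ethenyl-3-methyloxirane-2-carbothioate | C=C[C@@]1(C)O[C@H]1C(=O)Sc1ccccc1
F4 | step 16 | methyl (2Z,4S)-2-(acetoxymethyl)-5-[(2S,3R)-3-ethenyl-2-(hydroxymethyl)oxiran-2-yl]-4-{[(2R)-2-methylbutanoyl]oxy}-3-(trimethylstannyl)pent-2-enoate | COC(=O)/C(COC(C)=O)=C(\[Sn](C)(C)C)[C@@H](OC(=O)[C@H](C)CC)C[C@@]1(CO)O[C@@H]1C=C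
F5 | step 16 | methyl (2Z,4S)-2-(acetoxymethyl)-3-{[(2R,3R)-3-ethenyl-3-methyloxiran-2-yl]carbonyl}-5-[(2S,3R)-3-ethenyl-2-(hydroxymethyl)oxiran-2-yl]-4-{[(2R)-2-methylbutanoyl]oxy}pent-2-enoate | COC(=O)/C(COC(C)=O)=C(\C(=O)[C@@H]1O[C@]1(C)C=C)[C@@H](OC(=O)[C@H](C)CC)C[C@@]1(CO)O[C@@H]1C=C
F6 | step 17 | methyl (2Z,4S)-2-(acetoxymethyl)-5-[(2S,3R)-3-{(Z)-2-[(2R,3R)-3-formyl-2-methyloxiran-2-yl]ethenyl}-2-(hydroxymethyl)oxiran-2-yl]-3-iodo-4-{[(2R)-2-methylbutanoyl]oxy}pent-2-enoate | COC(=O)/C(COC(C)=O)=C(\I)[C@@H](OC(=O)[C@H](C)CC)C[C@@]1(CO)O[C@@H]1/C=C\[C@@]1(C)O[C@H]1C=O
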